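## Retrosynthetic overview

Ring A is the benzo ring of the benzofuran, ring B the furan ring, ring C the 3,5-dihydroxyphenyl ring; the side chain is C1'–C8' (geranyl numbering).

- Target 16 ⇐ tris-silyl ether 15 (fluoride) ⇐ C1'–C2' bond: benzylic chloride 11 (C1' on C7 of ring A) plus (E)-alkenylalane 14, made in the same flask from enyne 13 and Me3Al, which also installs the C3' methyl and fixes the E geometry of C2'=C3'.
- Enabling feature: C1' is a benzylic methylene on C7 of ring A (no β-hydrogen, flanked by O1 and the C6 oxygen) bonded to a trisubstituted E alkene whose C3' carries a methyl. This is the retron of syn-methylmetalation of a terminal alkyne followed by capture with a benzylic electrophile.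
- 11 ⇐ ester 7 (silylation, reduction, chlorination): C1' is the ester carbon of a 2,6-dihydroxybenzoate, so the C7 attachment between O1 and the C6 oxygen is fixed from the start.
- 7 ⇐ iodoresorcylate 5 + arylalkyne 3. Rings A and C are bought; ring B is closed in step 4 by domino Sonogashira coupling/5-endo-dig heteroannulation; no ring is formed afterwards.

Key step: step 9

Assumption: the SMILES is taken as the definition of the target (7-geranyl-6-hydroxy-2-(3,5-dihydroxyphenyl)benzofuran); equivalents quoted are intended amounts.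

## Route

Step 1
Reactants: 1 3,5-dihydroxybenzaldehyde
Product: 2 3,5-bis(tert-butyldimethylsilyloxy)benzaldehyde
Conditions: TBSCl (2.4 equiv), imidazole (5 equiv), DMF, rt
Reagents that add atoms: tert-butyldimethylsilyl chloride, CC(C)(C)[Si](C)(C)Cl
Why: Silylation of both phenols through the N-silylimidazolium species (silyl ether protection) should be clean, and the aldehyde is inert to these conditions.

Step 2
Reactants: 2 3,5-bis(tert-butyldimethylsilyloxy)benzaldehyde
Product: 3 1-ethynyl-3,5-bis(tert-butyldimethylsilyloxy)benzene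
Conditions: Me3SiCHN2, LiN(i-Pr)2, THF, −78 °C to rt
Reagents that add atoms: trimethylsilyldiazomethane, C[Si](C)(C)C=[N+]=[N-]
Why: Colvin rearrangement (addition of the lithiated diazo compound, Peterson-type elimination, loss of N2 and 1,2-hydrogen shift of the alkylidene carbene) should give the terminal alkyne under aprotic conditions that spare the aryl silyl ethers.

Step 3
Reactants: 4 methyl 2,6-dihydroxybenzoate
Product: 5 methyl 2,6-dihydroxy-3-iodobenzoate
Conditions: N-iodosuccinimide (1.0 equiv), MeCN, 0 °C, dark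
Reagents that add atoms: N-iodosuccinimide, O=C1CCC(=O)N1I
Why: Electrophilic aromatic iodination should go to C3 (equivalent to C5), which is ortho to one hydroxyl and para to the other, whereas C4 is meta to both; one equivalent at low temperature limits double iodination.

Step 4
Reactants: 5 methyl 2,6-dihydroxy-3-iodobenzoate; 3 1-ethynyl-3,5-bis(tert-butyldimethylsilyloxy)benzene
Product: 7 methyl 2-[3,5-bis(tert-butyldimethylsilyloxy)phenyl]-6-hydroxy-1-benzofuran-7-carboxylate, via diarylalkyne 6 (not isolated)
Conditions: PdCl2(PPh3)2 (3 mol%), CuI (6 mol%), Et3N, DMF, rt then 70 °C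
Reagents that add atoms: none
Why: Sonogashira coupling followed by 5-endo-dig attack of the C2 hydroxyl on the metal-activated alkyne (domino coupling/heteroannulation of an o-iodophenol) should close ring B, and the C6 hydroxyl, para to the alkyne, cannot cyclise.

Step 5
Reactants: 7 methyl 2-[3,5-bis(tert-butyldimethylsilyloxy)phenyl]-6-hydroxy-1-benzofuran-7-carboxylate
Product: 8 methyl 6-(tert-butyldimethylsilyloxy)-2-[3,5-bis(tert-butyldimethylsilyloxy)phenyl]-1-benzofuran-7-carboxylate
Conditions: TBSOTf, 2,6-lutidine, CH2Cl2, 0 °C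
Reagents that add atoms: tert-butyldimethylsilyl trifluoromethanesulfonate, CC(C)(C)[Si](C)(C)OS(=O)(=O)C(F)(F)F
Why: Silylation with the silyl triflate should overcome the hydrogen bond of the salicylate-type C6 hydroxyl to the ester (silyl ether protection).

Step 6
Reactants: 8 methyl 6-(tert-butyldimethylsilyloxy)-2-[3,5-bis(tert-butyldimethylsilyloxy)phenyl]-1-benzofuran-7-carboxylate
Product: 9 {6-(tert-butyldimethylsilyloxy)-2-[3,5-bis(tert-butyldimethylsilyloxy)phenyl]-1-benzofuran-7-yl}methanol
Conditions: i-Bu2AlH (3 equiv), toluene, −78 to −20 °C; aqueous potassium sodium tartrate (KNaC4H4O6)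
Reagents that add atoms: none
Why: Hydride reduction of the ester to the primary alcohol with i-Bu2AlH should leave the aryl silyl ethers intact, and the aluminium alkoxide in a non-polar solvent at low temperature should not pick up the neighbouring silyl group.

Step 7
Reactants: 9 {6-(tert-butyldimethylsilyloxy)-2-[3,5-bis(tert-butyldimethylsilyloxy)phenyl]-1-benzofuran-7-yl}methanol
Product: 11 7-(chloromethyl)-6-(tert-butyldimethylsilyloxy)-2-[3,5-bis(tert-butyldimethylsilyloxy)phenyl]-1-benzofuran, via benzylic mesylate 10 (not isolated)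
Conditions: MsCl, 2,4,6-collidine, LiCl, DMF, 0 °C; used directly after a cold work-up
Reagents that add atoms: methanesulfonyl chloride, CS(=O)(=O)Cl (mesyl group of 10 only); lithium chloride, [Li+].[Cl-] (chlorine of 11)
Why: Mesylation and in situ SN2 displacement by chloride under amine-buffered, acid-free conditions should give the benzylic chloride without cleaving silyl ethers.

Step 8
Reactants: 12 5-bromo-2-methylpent-2-ene
Product: 13 6-methylhept-5-en-1-yne
Conditions: LiC≡CH·H2NCH2CH2NH2 (lithium acetylide–ethylenediamine complex), DMSO, 10 °C to rt; distillation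
Reagents that add atoms: lithium acetylide ethylenediamine complex, [Li+].[C-]#C.NCCN
Why: SN2 alkylation of the acetylide by the primary homoallylic bromide in a dipolar aprotic solvent should give the terminal enyne.

Step 9
Reactants: 13 6-methylhept-5-en-1-yne; 11 7-(chloromethyl)-6-(tert-butyldimethylsilyloxy)-2-[3,5-bis(tert-butyldimethylsilyloxy)phenyl]-1-benzofuran
Product: 15 6-(tert-butyldimethylsilyloxy)-2-[3,5-bis(tert-butyldimethylsilyloxy)phenyl]-7-[(2E)-3,7-dimethylocta-2,6-dien-1-yl]-1-benzofuran, via alkenylalane 14 (not isolated)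
Conditions: 13 (1.5 equiv), Me3Al (3 equiv), Cp2ZrCl2 (0.3 equiv), ClCH2CH2Cl, 0 °C to rt; volatiles removed in vacuo, hexane extract decanted from zirconium salts, THF; then 11 (1.0 equiv), NiCl2(PPh3)2 (5 mol%) pre-reduced with n-BuLi (10 mol%) to zerovalent nickel, THF, 0 °C to rt
Reagents that add atoms: trimethylaluminium, C[Al](C)C
Why: Negishi carboalumination is merged with a nickel-catalysed cross-coupling: Cp2ZrCl2/Me3Al should deliver methyl and aluminium syn across the terminal alkyne of 13, methyl to the internal carbon and aluminium to the terminal one, giving the (E)-alkenylalane 14 and leaving the trisubstituted C6'=C7' alkene untouched. Zerovalent nickel should then insert into the benzylic C–Cl bond of 11, the alkenyl group should transmetalate from aluminium in preference to methyl, and reductive elimination should form the C1'–C2' bond with retention of alkene geometry. The closest known reaction type is the one-pot carboalumination/benzylic chloride coupling used to attach polyprenyl chains to electron-rich chloromethylarenes. No ring is closed and no stereocentre is formed; the only stereochemical element, the E geometry of C2'=C3', is controlled by the syn stereospecificity of the carbometalation and the stereoretentive coupling. The step needs regioselective methylmetalation (secured by the terminal alkyne, which takes the metal on its unsubstituted carbon), freedom from β-hydride elimination (C1' has no β-hydrogen on the ring side) and suppression of Lewis-acid ionisation of the electron-rich benzylic chloride (excess Me3Al is evaporated and the coupling is run in coordinating THF).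

Step 10
Reactants: 15 6-(tert-butyldimethylsilyloxy)-2-[3,5-bis(tert-butyldimethylsilyloxy)phenyl]-7-[(2E)-3,7-dimethylocta-2,6-dien-1-yl]-1-benzofuran
Product: 16 5-{7-[(2E)-3,7-dimethylocta-2,6-dien-1-yl]-6-hydroxy-1-benzofuran-2-yl}benzene-1,3-diol (Mulberrofuran l, the target)
Conditions: Bu4NF (3.5 equiv), AcOH (3.5 equiv), degassed THF, 0 °C
Reagents that add atoms: none
Why: Fluoride cleavage of the three aryl silyl ethers, buffered with acetic acid, should free the phenols without acid that could cyclise the C6 hydroxyl onto the C2'=C3' alkene or isomerise the skipped diene.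

## Compound list

1 | 3,5-dihydroxybenzaldehyde | O=Cc1cc(O)cc(O)c1 | starting material
2 | 3,5-bis(tert-butyldimethylsilyloxy)benzaldehyde | O=Cc1cc(O[Si](C)(C)C(C)(C)C)cc(O[Si](C)(C)C(C)(C)C)c1 | intermediate
3 | 1-ethynyl-3,5-bis(tert-butyldimethylsilyloxy)benzene | C#Cc1cc(O[Si](C)(C)C(C)(C)C)cc(O[Si](C)(C)C(C)(C)C)c1 | intermediate
4 | methyl 2,6-dihydroxybenzoate | COC(=O)c1c(O)cccc1O | starting material
5 | methyl 2,6-dihydroxy-3-iodobenzoate | COC(=O)c1c(O)ccc(I)c1O | intermediate
6 | methyl 3-{[3,5-bis(tert-butyldimethylsilyloxy)phenyl]ethynyl}-2,6-dihydroxybenzoate (diarylalkyne) | COC(=O)c1c(O)ccc(C#Cc2cc(O[Si](C)(C)C(C)(C)C)cc(O[Si](C)(C)C(C)(C)C)c2)c1O | intermediate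
7 | methyl 2-[3,5-bis(tert-butyldimethylsilyloxy)phenyl]-6-hydroxy-1-benzofuran-7-carboxylate | COC(=O)c1c(O)ccc2cc(-c3cc(O[Si](C)(C)C(C)(C)C)cc(O[Si](C)(C)C(C)(C)C)c3)oc12 | intermediate
8 | methyl 6-(tert-butyldimethylsilyloxy)-2-[3,5-bis(tert-butyldimethylsilyloxy)phenyl]-1-benzofuran-7-carboxylate | COC(=O)c1c(O[Si](C)(C)C(C)(C)C)ccc2cc(-c3cc(O[Si](C)(C)C(C)(C)C)cc(O[Si](C)(C)C(C)(C)C)c3)oc12 | intermediate
9 | {6-(tert-butyldimethylsilyloxy)-2-[3,5-bis(tert-butyldimethylsilyloxy)phenyl]-1-benzofuran-7-yl}methanol | OCc1c(O[Si](C)(C)C(C)(C)C)ccc2cc(-c3cc(O[Si](C)(C)C(C)(C)C)cc(O[Si](C)(C)C(C)(C)C)c3)oc12 | intermediate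
10 | {6-(tert-butyldimethylsilyloxy)-2-[3,5-bis(tert-butyldimethylsilyloxy)phenyl]-1-benzofuran-7-yl}methyl methanesulfonate (benzylic mesylate) | CS(=O)(=O)OCc1c(O[Si](C)(C)C(C)(C)C)ccc2cc(-c3cc(O[Si](C)(C)C(C)(C)C)cc(O[Si](C)(C)C(C)(C)C)c3)oc12 | intermediate
11 | 7-(chloromethyl)-6-(tert-butyldimethylsilyloxy)-2-[3,5-bis(tert-butyldimethylsilyloxy)phenyl]-1-benzofuran | ClCc1c(O[Si](C)(C)C(C)(C)C)ccc2cc(-c3cc(O[Si](C)(C)C(C)(C)C)cc(O[Si](C)(C)C(C)(C)C)c3)oc12 | intermediate
12 | 5-bromo-2-methylpent-2-ene | CC(C)=CCCBr | starting material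
13 | 6-methylhept-5-en-1-yne | CC(C)=CCCC#C | intermediate
14 | [(1E)-2,6-dimethylhepta-1,5-dien-1-yl]dimethylalane (alkenylalane) | CC(C)=CCC/C(C)=C/[Al](C)C | intermediate
15 | 6-(tert-butyldimethylsilyloxy)-2-[3,5-bis(tert-butyldimethylsilyloxy)phenyl]-7-[(2E)-3,7-dimethylocta-2,6-dien-1-yl]-1-benzofuran | CC(C)=CCC/C(C)=C/Cc1c(O[Si](C)(C)C(C)(C)C)ccc2cc(-c3cc(O[Si](C)(C)C(C)(C)C)cc(O[Si](C)(C)C(C)(C)C)c3)oc12 | intermediate
16 | 5-{7-[(2E)-3,7-dimethylocta-2,6-dien-1-yl]-6-hydroxy-1-benzofuran-2-yl}benzene-1,3-diol (Mulberrofuran l) | CC(C)=CCC/C(C)=C/Cc1c(O)ccc2cc(-c3cc(O)cc(O)c3)oc12 | target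

## Step count and risks

Total step count: 10. Longest linear sequence: 8 steps (steps 1, 2, 4, 5, 6, 7, 9, 10 from compound 1).

**Step 9.** What may go wrong: ionisation of the electron-rich benzylic chloride by Lewis-acidic aluminium species, leading to methyl transfer or Friedel–Crafts self-alkylation, or alkenyl transmetalation so slow that reductive homocoupling of the benzylic partner wins. The fallback reverses the polarity and removes aluminium before the benzylic partner is introduced; it sets out from 13 and 11 and comes back at 15. Alane 14, made from 13 as in step 9, would be quenched with I2 in THF at −30 °C to give (1E)-1-iodo-2,6-dimethylhepta-1,5-diene F1 by stereoretentive iododealumination. Chloride 11 would be treated with Zn dust and LiCl in THF to give ({6-(tert-butyldimethylsilyloxy)-2-[3,5-bis(tert-butyldimethylsilyloxy)phenyl]-1-benzofuran-7-yl}methyl)zinc chloride F2 by direct zinc insertion. Negishi coupling of F2 with F1 under Pd(PPh3)4 (zerovalent palladium) in THF at rt should form the same C1'–C2' bond and give 15.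

**Step 7.** What may go wrong: ionisation of the o-silyloxybenzyl chloride as it forms or is handled, with loss of the C6 silyl group and oligomerisation through a quinone methide. The fallback makes that quinone methide the intended intermediate; it sets out from 7 and comes back at 16.
- Reduction of 7 with i-Bu2AlH (toluene, −78 to 0 °C) should give 2-[3,5-bis(tert-butyldimethylsilyloxy)phenyl]-7-(hydroxymethyl)-1-benzofuran-6-ol F3.
- Selective acylation of the more acidic phenol with Boc2O (i-Pr2NEt, cat. DMAP, CH2Cl2, 0 °C) should give tert-butyl {2-[3,5-bis(tert-butyldimethylsilyloxy)phenyl]-7-(hydroxymethyl)-1-benzofuran-6-yl} carbonate F4.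
- The iodide (1E)-1-iodo-2,6-dimethylhepta-1,5-diene F1 would be converted with t-BuLi (2 equiv, Et2O, −78 °C) and MgBr2·OEt2 into [(1E)-2,6-dimethylhepta-1,5-dien-1-yl]magnesium bromide F5.
- F4 would be deprotonated with MeMgBr (1 equiv, THF, −78 °C), treated with F5 and warmed. The alkoxide should take over the carbonate group, tert-butyl carbonate should be expelled to give the o-quinone methide spanning the C6 oxygen, C6, C7 and C1', and F5 should add 1,4 at C1'. This gives 2-[3,5-bis(tert-butyldimethylsilyloxy)phenyl]-7-[(2E)-3,7-dimethylocta-2,6-dien-1-yl]-1-benzofuran-6-ol F6.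
- Bu4NF/AcOH in THF would then give 16.

**Step 4.** What may go wrong: transfer or loss of the aryl silyl groups to the phenoxides of 5 in hot amine/DMF, or stalling at the uncyclised alkyne because the C2 hydroxyl is tied up in a hydrogen bond to the ester. The fallback postpones all silylation until ring B exists, so that forcing annulation conditions become possible; it sets out from 1 and 5 and comes back at 8. Ohira–Bestmann homologation of unprotected 1 (dimethyl (1-diazo-2-oxopropyl)phosphonate, K2CO3, MeOH, rt) should give 5-ethynylbenzene-1,3-diol F7. Domino Sonogashira coupling/heteroannulation of F7 with 5 (PdCl2(PPh3)2, CuI, Et3N, DMF, up to 90 °C) should give methyl 2-(3,5-dihydroxyphenyl)-6-hydroxy-1-benzofuran-7-carboxylate F8. Exhaustive silylation with TBSOTf (3.5 equiv) and 2,6-lutidine in CH2Cl2 should give 8.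

## Further compounds

F1 | step 9 | (1E)-1-iodo-2,6-dimethylhepta-1,5-diene | CC(C)=CCC/C(C)=C/I
F2 | step 9 | ({6-(tert-butyldimethylsilyloxy)-2-[3,5-bis(tert-butyldimethylsilyloxy)phenyl]-1-benzofuran-7-yl}methyl)zinc chloride | Cl[Zn]Cc1c(O[Si](C)(C)C(C)(C)C)ccc2cc(-c3cc(O[Si](C)(C)C(C)(C)C)cc(O[Si](C)(C)C(C)(C)C)c3)oc12
F3 | step 7 | 2-[3,5-bis(tert-butyldimethylsilyloxy)phenyl]-7-(hydroxymethyl)-1-benzofuran-6-ol | OCc1c(O)ccc2cc(-c3cc(O[Si](C)(C)C(C)(C)C)cc(O[Si](C)(C)C(C)(C)C)c3)oc12
F4 | step 7 | tert-butyl {2-[3,5-bis(tert-butyldimethylsilyloxy)phenyl]-7-(hydroxymethyl)-1-benzofuran-6-yl} carbonate | CC(C)(C)OC(=O)Oc1ccc2cc(-c3cc(O[Si](C)(C)C(C)(C)C)cc(O[Si](C)(C)C(C)(C)C)c3)oc2c1CO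
F5 | step 7 | [(1E)-2,6-dimethylhepta-1,5-dien-1-yl]magnesium bromide | CC(C)=CCC/C(C)=C/[Mg]Br
F6 | step 7 | 2-[3,5-bis(tert-butyldimethylsilyloxy)phenyl]-7-[(2E)-3,7-dimethylocta-2,6-dien-1-yl]-1-benzofuran-6-ol | CC(C)=CCC/C(C)=C/Cc1c(O)ccc2cc(-c3cc(O[Si](C)(C)C(C)(C)C)cc(O[Si](C)(C)C(C)(C)C)c3)oc12
F7 | step 4 | 5-ethynylbenzene-1,3-diol | C#Cc1cc(O)cc(O)c1
F8 | step 4 | methyl 2-(3,5-dihydroxyphenyl)-6-hydroxy-1-benzofuran-7-carboxylate | COC(=O)c1c(O)ccc2cc(-c3cc(O)cc(O)c3)oc12
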